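A direct plan would close both carbocycles in one zinc chloride mediated Robinson annulation (bis-enone A1) and would set both carbinols by oxazaborolidine reduction. It would then create C8 from carbon monoxide in a carbonylative Stille coupling of the β-ring allylic chloride A2 with the C29 polyenyl stannane A3.
Its weakest steps would be:
- the annulation, which would leave the future C6' uncontrolled, so that half of the material would be the wrong diastereomer and the β ring would need a Mitsunobu inversion;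
- the hydrostannation leading to A3, whose regiochemistry would rest on one propargylic hydroxyl;
- the three-component carbonylative coupling, where direct allyl–vinyl coupling, allylic transposition and protodestannylation would compete on a light-sensitive octaene.

The route rests on a temporary ether bond between O19 and C12. Atoms O19, C19, C9, C10, C11 and C12 are held in a 3-acyl-5,6-dihydro-2H-pyran, closed by olefin metathesis on a small fragment and carried through the union of two C20 halves at C15=C15'. In the last step, base would remove H11 (γ to the C8 ketone) and expel O19 from C12: one operation would form C11=C12, free the 19-hydroxyl, deliver C9=C10 with the ring-fixed geometry and complete the chromophore. No carbonylation and no stannane are needed; C7–C8 comes from an ene reaction, and C6' is relayed from C3' by anti-SN2' substitution, so no diastereomer is discarded.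

Key step: step 22

Remark: atom numbers such as C8, C19 and C6' follow carotenoid numbering of the target; (4R,6R)-actinol 1 and the C5 acetal aldehyde 6 are taken as purchasable industrial intermediates; compounds 7 to 13 and 32 are carried as both C12 epimers, a centre that step 22 erases.

Step 1
Reactants: 1 (4R,6R)-4-hydroxy-2,2,6-trimethylcyclohexan-1-one (actinol)
Product: 2 (4R,6R)-4-[(tert-butyldimethylsilyl)oxy]-2,2,6-trimethylcyclohexan-1-one
Conditions: TBSCl (1.2 equiv), imidazole (2.5 equiv), DMF, rt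
Reagents that add atoms: tert-butyldimethylsilyl chloride, CC(C)(C)[Si](C)(C)Cl
Why: Silyl ether formation masks the only hydroxyl ahead of the ylide, Lewis acid and organometallic steps, and the purchased carbinol centre, which becomes C3 of the β ring, is not touched.

Step 2
Reactants: 2 (4R,6R)-4-[(tert-butyldimethylsilyl)oxy]-2,2,6-trimethylcyclohexan-1-one
Product: 3 tert-butyldimethyl{[(1R,5R)-3,3,5-trimethyl-4-methylidenecyclohexyl]oxy}silane
Conditions: Ph3PCH3Br (3 equiv), KOt-Bu (3 equiv), toluene, 90 °C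
Reagents that add atoms: methyltriphenylphosphonium bromide, C[P+](c1ccccc1)(c1ccccc1)c1ccccc1.[Br-]
Why: Wittig methylenation under the forcing conditions usual for 2,2,6-trimethylcyclohexanones installs C7 as an exocyclic methylene, and any epimerisation at the methyl-bearing carbon is harmless because that centre becomes sp2 in step 3.

Step 3
Reactants: 3 tert-butyldimethyl{[(1R,5R)-3,3,5-trimethyl-4-methylidenecyclohexyl]oxy}silane
Product: 4 2-{(4R)-4-[(tert-butyldimethylsilyl)oxy]-2,6,6-trimethylcyclohex-1-en-1-yl}ethan-1-ol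
Conditions: (CH2O)n (2 equiv), Me2AlCl (1.5 equiv), CH2Cl2, 0 °C to rt
Reagents that add atoms: formaldehyde (as paraformaldehyde), C=O
Why: Carbonyl-ene reaction of the formaldehyde–Me2AlCl complex bonds C7 to C8 while the only allylic hydrogen, at C5, is transferred, so the double bond can only move into the tetrasubstituted C5=C6 position of the β ring.

Step 4
Reactants: 4 2-{(4R)-4-[(tert-butyldimethylsilyl)oxy]-2,6,6-trimethylcyclohex-1-en-1-yl}ethan-1-ol
Product: 5 {(4R)-4-[(tert-butyldimethylsilyl)oxy]-2,6,6-trimethylcyclohex-1-en-1-yl}acetaldehyde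
Conditions: Dess–Martin periodinane (1.3 equiv), NaHCO3, CH2Cl2, 0 °C to rt; used at once
Reagents that add atoms: none
Why: Dess–Martin oxidation under buffered, non-basic conditions gives the β,γ-unsaturated aldehyde without moving the ring double bond, whose conjugation would need a strained exocyclic alkene between the gem-dimethyl and methyl groups.

Step 5
Reactants: 6 (2E)-4,4-dimethoxy-2-methylbut-2-enal
Product: 7 (2E)-1,1-dimethoxy-3-methylhepta-2,6-dien-4-ol (racemic)
Conditions: CH2=CHCH2MgBr (1.1 equiv), Et2O, -78 °C; aq. NH4Cl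
Reagents that add atoms: allylmagnesium bromide, C=CC[Mg]Br
Why: Grignard 1,2-addition to the enal supplies C10 and C11 and makes C12 a carbinol, which is left racemic because it becomes sp2 in step 22, while the acetal keeps C15 masked.

Step 6
Reactants: 7 (2E)-1,1-dimethoxy-3-methylhepta-2,6-dien-4-ol
Product: 8 (2E)-4-[(2-bromoprop-2-en-1-yl)oxy]-1,1-dimethoxy-3-methylhepta-2,6-diene (racemic)
Conditions: NaH (1.3 equiv), 2,3-dibromopropene (1.5 equiv), tetrabutylammonium iodide (0.05 equiv), THF, 0 °C to rt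
Reagents that add atoms: 2,3-dibromoprop-1-ene, BrCC(Br)=C
Why: Williamson etherification at the allylic CH2Br makes the temporary O19–C12 ether and brings in C19 and C9, the vinylic bromide being inert to the alkoxide and the low temperature keeping the sodium alkoxide of this 1,5-dien-3-ol from oxy-Cope rearrangement.

Step 7
Reactants: 5 {(4R)-4-[(tert-butyldimethylsilyl)oxy]-2,6,6-trimethylcyclohex-1-en-1-yl}acetaldehyde; 8 (2E)-4-[(2-bromoprop-2-en-1-yl)oxy]-1,1-dimethoxy-3-methylhepta-2,6-diene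
Product: 10 1-{(4R)-4-[(tert-butyldimethylsilyl)oxy]-2,6,6-trimethylcyclohex-1-en-1-yl}-3-({[(2E)-1,1-dimethoxy-3-methylhepta-2,6-dien-4-yl]oxy}methyl)but-3-en-2-ol (mixture at both carbinol-derived centres), via alkenylchromium dichloride 9 (not isolated)
Conditions: 8 (1.5 equiv), CrCl2 (4 equiv), NiCl2 (0.02 equiv), DMF, rt; aq. NH4Cl
Reagents that add atoms: none
Why: Nozaki–Hiyama–Kishi coupling (nickel-catalysed formation of the alkenyl organometal of trivalent chromium, then 1,2-addition) forms C8–C9 under non-basic conditions that spare the enolisable β,γ-unsaturated aldehyde, the acetal and the silyl ether, and the new carbinol centre is uncontrolled because step 9 oxidises it.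

Step 8
Reactants: 10 1-{(4R)-4-[(tert-butyldimethylsilyl)oxy]-2,6,6-trimethylcyclohex-1-en-1-yl}-3-({[(2E)-1,1-dimethoxy-3-methylhepta-2,6-dien-4-yl]oxy}methyl)but-3-en-2-ol
Product: 11 1-{6-[(2E)-4,4-dimethoxybut-2-en-2-yl]-5,6-dihydro-2H-pyran-3-yl}-2-{(4R)-4-[(tert-butyldimethylsilyl)oxy]-2,6,6-trimethylcyclohex-1-en-1-yl}ethan-1-ol (diastereomer mixture)
Conditions: second-generation Grubbs catalyst (0.05 equiv), CH2Cl2 (5 mM), 40 °C
Reagents that add atoms: none
Why: Ring-closing olefin metathesis of the terminal and the 1,1-disubstituted alkene closes the six-membered dihydropyran, in which C9=C10 can only have C19 and C11 cis, while the tri- and tetrasubstituted alkenes could only close strained or tetrasubstituted rings and stay out.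

Step 9
Reactants: 11 1-{6-[(2E)-4,4-dimethoxybut-2-en-2-yl]-5,6-dihydro-2H-pyran-3-yl}-2-{(4R)-4-[(tert-butyldimethylsilyl)oxy]-2,6,6-trimethylcyclohex-1-en-1-yl}ethan-1-ol
Product: 12 1-{6-[(2E)-4,4-dimethoxybut-2-en-2-yl]-5,6-dihydro-2H-pyran-3-yl}-2-{(4R)-4-[(tert-butyldimethylsilyl)oxy]-2,6,6-trimethylcyclohex-1-en-1-yl}ethan-1-one (C12 epimers)
Conditions: Dess–Martin periodinane (1.3 equiv), NaHCO3, CH2Cl2, 0 °C to rt
Reagents that add atoms: none
Why: Dess–Martin oxidation of the allylic carbinol gives the C8 ketone as a 3-acyl-5,6-dihydro-2H-pyran and removes the uncontrolled carbinol centre, the neutral conditions leaving both the C5=C6 bond and H11 in place.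

Step 10
Reactants: 12 1-{6-[(2E)-4,4-dimethoxybut-2-en-2-yl]-5,6-dihydro-2H-pyran-3-yl}-2-{(4R)-4-[(tert-butyldimethylsilyl)oxy]-2,6,6-trimethylcyclohex-1-en-1-yl}ethan-1-one
Product: 13 (2E)-3-(5-{[(4R)-4-hydroxy-2,6,6-trimethylcyclohex-1-en-1-yl]acetyl}-3,6-dihydro-2H-pyran-2-yl)but-2-enal (C12 epimers)
Conditions: aq. HF (48%, 5 equiv), MeCN–H2O, 0 °C to rt; NaHCO3
Reagents that add atoms: water, O
Why: Acetal hydrolysis frees the C15 aldehyde and fluoride-assisted desilylation frees the C3 hydroxyl in one operation, and the ring ether at C12 survives because its allylic alkene becomes conjugated with the aldehyde and does not support ionisation.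

Step 11
Reactants: 14 2,6,6-trimethylcyclohex-2-ene-1,4-dione (ketoisophorone)
Product: 15 (4R)-4-hydroxy-2,6,6-trimethylcyclohex-2-en-1-one
Conditions: (S)-2-methyl-CBS-oxazaborolidine (0.2 equiv), catecholborane (1.5 equiv), toluene, -78 °C; MeOH quench, aq. Na2CO3 wash
Reagents that add atoms: none
Why: Corey–Bakshi–Shibata reduction reaches only the unhindered C4 carbonyl (the other is flanked by the gem-dimethyl and the methyl-bearing alkene carbon) and, with the alkenyl flank as the large group, the (S)-catalyst should give the 4R carbinol that becomes C3'.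

Step 12
Reactants: 15 (4R)-4-hydroxy-2,6,6-trimethylcyclohex-2-en-1-one
Product: 16 (4R)-2,6,6-trimethyl-4-[(triethylsilyl)oxy]cyclohex-2-en-1-one
Conditions: Et3SiCl (1.2 equiv), imidazole (2.5 equiv), DMF, 0 °C to rt
Reagents that add atoms: chlorotriethylsilane, CC[Si](Cl)(CC)CC
Why: Silylation gives a bulky group that steers the epoxidation to the opposite face and that is later lost in the acidic phosphonium salt formation without a step of its own.

Step 13
Reactants: 16 (4R)-2,6,6-trimethyl-4-[(triethylsilyl)oxy]cyclohex-2-en-1-one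
Product: 17 (1S,5R,6S)-1,3,3-trimethyl-5-[(triethylsilyl)oxy]-7-oxabicyclo[4.1.0]heptan-2-one
Conditions: t-BuOOH (2 equiv, in decane), DBU (1.2 equiv), CH2Cl2, 0 °C to rt
Reagents that add atoms: tert-butyl hydroperoxide, CC(C)(C)OO
Why: Weitz–Scheffer nucleophilic epoxidation, in which the peroxide anion adds to the β-carbon anti to the neighbouring silyloxy group and the enolate closes the oxirane on that face, sets the epoxide oxygen trans to the C3' oxygen.

Step 14
Reactants: 17 (1S,5R,6S)-1,3,3-trimethyl-5-[(triethylsilyl)oxy]-7-oxabicyclo[4.1.0]heptan-2-one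
Product: 19 (1R,6R)-2,4,4-trimethyl-6-[(triethylsilyl)oxy]cyclohex-2-en-1-ol, via epoxy hydrazone 18 (not isolated)
Conditions: N2H4·H2O (4 equiv), AcOH (0.2 equiv), MeOH, 0 °C to rt
Reagents that add atoms: none
Why: Wharton transposition (hydrazone formation, opening of the oxirane to an alkenyl diazene, loss of N2) turns the C6' carbonyl into the C5'=C6' alkene and leaves an allylic alcohol at C4' with the configuration of the epoxide carbon, that is trans to the silyl ether.

Step 15
Reactants: 19 (1R,6R)-2,4,4-trimethyl-6-[(triethylsilyl)oxy]cyclohex-2-en-1-ol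
Product: 20 (1S,6R)-2,4,4-trimethyl-6-[(triethylsilyl)oxy]cyclohex-2-en-1-yl pyridine-2-carboxylate
Conditions: picolinic acid (1.5 equiv), PPh3 (1.5 equiv), DIAD (1.5 equiv), THF, 0 °C to rt
Reagents that add atoms: pyridine-2-carboxylic acid, OC(=O)c1ccccn1
Why: Mitsunobu esterification inverts C4' by SN2 displacement (the γ-carbon is neopentylic, so SN2' is not expected) and in the same step installs the chelating picolinate leaving group cis to the silyl ether.

Step 16
Reactants: 21 (2E)-3-methylpent-2-en-4-yn-1-ol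
Product: 22 (2E)-3-methylpent-2-en-4-ynal
Conditions: MnO2 (activated, 15 equiv), CH2Cl2, rt
Reagents that add atoms: none
Why: MnO2 oxidation of the primary allylic alcohol stops at the aldehyde and leaves the alkyne and the E alkene alone.

Step 17
Reactants: 22 (2E)-3-methylpent-2-en-4-ynal; 23 ethyl (2E)-4-(diethoxyphosphoryl)-3-methylbut-2-enoate
Product: 25 ethyl (2E,4E,6E)-3,7-dimethylnona-2,4,6-trien-8-ynoate, via lithiated phosphonate 24 (not isolated)
Conditions: 23 (1.2 equiv), LiN(SiMe3)2 (1.2 equiv), THF, -78 °C; then 22, -78 to 0 °C; 2Z isomer removed on SiO2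
Reagents that add atoms: none
Why: Horner–Wadsworth–Emmons olefination with the vinylogous phosphonate anion builds the E C11'=C12' bond and extends the chain to C15' in one step.

Step 18
Reactants: 25 ethyl (2E,4E,6E)-3,7-dimethylnona-2,4,6-trien-8-ynoate; 20 (1S,6R)-2,4,4-trimethyl-6-[(triethylsilyl)oxy]cyclohex-2-en-1-yl pyridine-2-carboxylate
Product: 28 ethyl (2E,4E,6E,8E)-3,7-dimethyl-9-{(1R,4R)-2,6,6-trimethyl-4-[(triethylsilyl)oxy]cyclohex-2-en-1-yl}nona-2,4,6,8-tetraenoate, via alkenylzirconocene chloride 26 (not isolated), via alkenylcopper 27 (not isolated)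
Conditions: 25 (1.3 equiv), Cp2Zr(H)Cl (1.4 equiv), THF, rt, dark; then CuBr·SMe2 (1.4 equiv), MgBr2·OEt2 (2 equiv), -40 °C; then 20, -40 to 0 °C; aq. NH4Cl
Reagents that add atoms: none
Why: Syn hydrozirconation of the terminal alkyne gives the E alkenylzirconocene, transmetalation gives the alkenyl organometal of monovalent copper, and copper-mediated allylic substitution of the magnesium-chelated picolinate is γ-selective and anti, so C7' adds to C6' on the face opposite the leaving group, trans to the C3' oxygen, while the double bond moves to C4'=C5'.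

Step 19
Reactants: 28 ethyl (2E,4E,6E,8E)-3,7-dimethyl-9-{(1R,4R)-2,6,6-trimethyl-4-[(triethylsilyl)oxy]cyclohex-2-en-1-yl}nona-2,4,6,8-tetraenoate
Product: 29 (2E,4E,6E,8E)-3,7-dimethyl-9-{(1R,4R)-2,6,6-trimethyl-4-[(triethylsilyl)oxy]cyclohex-2-en-1-yl}nona-2,4,6,8-tetraen-1-ol
Conditions: i-Bu2AlH (2.5 equiv), CH2Cl2, -78 °C; aq. KNaC4H4O6
Reagents that add atoms: none
Why: 1,2-Reduction of the conjugated ester by i-Bu2AlH gives the primary polyenylic alcohol without touching the tetraene, the silyl ether or the stereocentres.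

Step 20
Reactants: 29 (2E,4E,6E,8E)-3,7-dimethyl-9-{(1R,4R)-2,6,6-trimethyl-4-[(triethylsilyl)oxy]cyclohex-2-en-1-yl}nona-2,4,6,8-tetraen-1-ol
Product: 30 {(2E,4E,6E,8E)-9-[(1R,4R)-4-hydroxy-2,6,6-trimethylcyclohex-2-en-1-yl]-3,7-dimethylnona-2,4,6,8-tetraen-1-yl}triphenylphosphonium bromide
Conditions: PPh3·HBr (1.1 equiv), MeOH, 0 °C to rt, dark
Reagents that add atoms: triphenylphosphine hydrobromide, [Br-].c1ccc(cc1)[PH+](c1ccccc1)c1ccccc1
Why: Phosphonium salt formation through the polyenyl cation, as for retinyl salts, takes place at the primary tetraenylic alcohol while the acidic methanol removes the triethylsilyl group, and the ring allylic alcohol, which ionises far more slowly, keeps its configuration.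

Step 21
Reactants: 30 {(2E,4E,6E,8E)-9-[(1R,4R)-4-hydroxy-2,6,6-trimethylcyclohex-2-en-1-yl]-3,7-dimethylnona-2,4,6,8-tetraen-1-yl}triphenylphosphonium bromide; 13 (2E)-3-(5-{[(4R)-4-hydroxy-2,6,6-trimethylcyclohex-1-en-1-yl]acetyl}-3,6-dihydro-2H-pyran-2-yl)but-2-enal
Product: 32 (3R,3'R,6'R)-12,19-epoxy-3,3'-dihydroxy-7,8,11,12-tetrahydro-β,ε-caroten-8-one (C40 dihydropyran; C12 epimers; 15E/15Z mixture), via phosphorus ylide 31 (not isolated)
Conditions: 30 (1.1 equiv), 1,2-epoxybutane–EtOH (1:1), 75 °C, dark, Ar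
Reagents that add atoms: none
Why: Wittig olefination under neutral oxirane conditions (bromide opens the epoxide and the alkoxide so formed deprotonates the salt) joins the two C20 halves at C15=C15' chemoselectively at the aldehyde, and the 15Z/15E mixture together with any material whose pyran has already opened converges in step 22.

Step 22
Reactants: 32 (3R,3'R,6'R)-12,19-epoxy-3,3'-dihydroxy-7,8,11,12-tetrahydro-β,ε-caroten-8-one
Product: 35 (3R,3'R,6'R)-3,19,3'-trihydroxy-7,8-dihydro-β,ε-caroten-8-one (siphonaxanthin, all-E; CNP0183826.2), via sodium dienolate 33 (not isolated), via sodium alkoxide 34 (not isolated)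
Conditions: NaOMe (5 equiv), MeOH–THF (1:1), 0 °C to rt, dark, Ar; aq. NH4Cl; then n-heptane–EtOAc, reflux, 2 h (Z to E); crystallisation of the all-E isomer
Reagents that add atoms: none
Why: Methoxide reversibly removes H11, which is γ to the C8 ketone through C9=C10, and the dienolate expels O19 from C12 (E1cB, a vinylogous retro-oxa-Michael reaction), which forms C11=C12 and frees the 19-hydroxyl. The closest known reaction is the base opening of 6-substituted 5,6-dihydro-2H-pyran-2-ones to (2Z,4E)-dienoic acids, here with an alkoxide in place of a carboxylate as leaving group. No ring is closed: the temporary pyran is opened, C9=C10 emerges with CH2OH and C11 cis (9E) because they were ring neighbours, and C11=C12 should form E because the polyenyl group on C12 sits pseudo-equatorial, anti to C10, when the C12–O bond aligns with the dienolate π system; any Z isomer is equilibrated thermally together with C15=C15'. No stereocentre is made: C12, carried as both epimers, becomes sp2, and C3, C3' and C6' are not deprotonated under these conditions. The step needs cleavage of C12–O and not of C19–O, which is also β to the dienolate (at C9): that alternative gives a cross-conjugated 2-methylene enone which re-closes by oxa-Michael addition, and the C7 enolate has no leaving group and reverts, so the material should drain into the linear, fully conjugated octaenone. That gain in conjugation is the driving force, and polyenones of this type tolerate methanolic alkali.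

**Compound list**

1 | (4R,6R)-4-hydroxy-2,2,6-trimethylcyclohexan-1-one (actinol) | O=C1C(C)(C)C[C@H](O)C[C@H]1C | starting material
2 | (4R,6R)-4-[(tert-butyldimethylsilyl)oxy]-2,2,6-trimethylcyclohexan-1-one | O=C1C(C)(C)C[C@H](O[Si](C)(C)C(C)(C)C)C[C@H]1C | intermediate
3 | tert-butyldimethyl{[(1R,5R)-3,3,5-trimethyl-4-methylidenecyclohexyl]oxy}silane | C=C1C(C)(C)C[C@H](O[Si](C)(C)C(C)(C)C)C[C@H]1C | intermediate
4 | 2-{(4R)-4-[(tert-butyldimethylsilyl)oxy]-2,6,6-trimethylcyclohex-1-en-1-yl}ethan-1-ol | OCCC1=C(C)C[C@@H](O[Si](C)(C)C(C)(C)C)CC1(C)C | intermediate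
5 | {(4R)-4-[(tert-butyldimethylsilyl)oxy]-2,6,6-trimethylcyclohex-1-en-1-yl}acetaldehyde | O=CCC1=C(C)C[C@@H](O[Si](C)(C)C(C)(C)C)CC1(C)C | intermediate
6 | (2E)-4,4-dimethoxy-2-methylbut-2-enal | O=C/C(C)=C/C(OC)OC | starting material
7 | (2E)-1,1-dimethoxy-3-methylhepta-2,6-dien-4-ol (racemic) | COC(OC)/C=C(C)/C(O)CC=C | intermediate
8 | (2E)-4-[(2-bromoprop-2-en-1-yl)oxy]-1,1-dimethoxy-3-methylhepta-2,6-diene (racemic) | COC(OC)/C=C(C)/C(OCC(Br)=C)CC=C | intermediate
9 | dichlorido[3-{[(2E)-1,1-dimethoxy-3-methylhepta-2,6-dien-4-yl]oxy}prop-1-en-2-yl]chromium (alkenyl organometal of trivalent chromium) | COC(OC)/C=C(C)/C(OCC(=C)[Cr](Cl)Cl)CC=C | intermediate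
10 | 1-{(4R)-4-[(tert-butyldimethylsilyl)oxy]-2,6,6-trimethylcyclohex-1-en-1-yl}-3-({[(2E)-1,1-dimethoxy-3-methylhepta-2,6-dien-4-yl]oxy}methyl)but-3-en-2-ol (mixture at both carbinol-derived centres) | COC(OC)/C=C(C)/C(OCC(=C)C(O)CC1=C(C)C[C@@H](O[Si](C)(C)C(C)(C)C)CC1(C)C)CC=C | intermediate
11 | 1-{6-[(2E)-4,4-dimethoxybut-2-en-2-yl]-5,6-dihydro-2H-pyran-3-yl}-2-{(4R)-4-[(tert-butyldimethylsilyl)oxy]-2,6,6-trimethylcyclohex-1-en-1-yl}ethan-1-ol (diastereomer mixture) | COC(OC)/C=C(C)/C1CC=C(CO1)C(O)CC1=C(C)C[C@@H](O[Si](C)(C)C(C)(C)C)CC1(C)C | intermediate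
12 | 1-{6-[(2E)-4,4-dimethoxybut-2-en-2-yl]-5,6-dihydro-2H-pyran-3-yl}-2-{(4R)-4-[(tert-butyldimethylsilyl)oxy]-2,6,6-trimethylcyclohex-1-en-1-yl}ethan-1-one (C12 epimers) | COC(OC)/C=C(C)/C1CC=C(CO1)C(=O)CC1=C(C)C[C@@H](O[Si](C)(C)C(C)(C)C)CC1(C)C | intermediate
13 | (2E)-3-(5-{[(4R)-4-hydroxy-2,6,6-trimethylcyclohex-1-en-1-yl]acetyl}-3,6-dihydro-2H-pyran-2-yl)but-2-enal (C12 epimers) | O=C/C=C(C)/C1CC=C(CO1)C(=O)CC1=C(C)C[C@@H](O)CC1(C)C | intermediate
14 | 2,6,6-trimethylcyclohex-2-ene-1,4-dione (ketoisophorone) | CC1=CC(=O)CC(C)(C)C1=O | starting material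
15 | (4R)-4-hydroxy-2,6,6-trimethylcyclohex-2-en-1-one | CC1=C[C@H](O)CC(C)(C)C1=O | intermediate
16 | (4R)-2,6,6-trimethyl-4-[(triethylsilyl)oxy]cyclohex-2-en-1-one | CC1=C[C@H](O[Si](CC)(CC)CC)CC(C)(C)C1=O | intermediate
17 | (1S,5R,6S)-1,3,3-trimethyl-5-[(triethylsilyl)oxy]-7-oxabicyclo[4.1.0]heptan-2-one | C[C@]12O[C@H]1[C@H](O[Si](CC)(CC)CC)CC(C)(C)C2=O | intermediate
18 | hydrazone of 17 at the ring carbonyl | C[C@]12O[C@H]1[C@H](O[Si](CC)(CC)CC)CC(C)(C)C2=NN | intermediate
19 | (1R,6R)-2,4,4-trimethyl-6-[(triethylsilyl)oxy]cyclohex-2-en-1-ol | CC1=CC(C)(C)C[C@@H](O[Si](CC)(CC)CC)[C@@H]1O | intermediate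
20 | (1S,6R)-2,4,4-trimethyl-6-[(triethylsilyl)oxy]cyclohex-2-en-1-yl pyridine-2-carboxylate | CC1=CC(C)(C)C[C@@H](O[Si](CC)(CC)CC)[C@H]1OC(=O)c1ccccn1 | intermediate
21 | (2E)-3-methylpent-2-en-4-yn-1-ol | C#C/C(C)=C/CO | starting material
22 | (2E)-3-methylpent-2-en-4-ynal | C#C/C(C)=C/C=O | intermediate
23 | ethyl (2E)-4-(diethoxyphosphoryl)-3-methylbut-2-enoate | CCOC(=O)/C=C(\C)CP(=O)(OCC)OCC | starting material
24 | lithium salt of the carbanion of 23 (lithiated next to phosphorus) | CCOC(=O)/C=C(\C)[CH-]P(=O)(OCC)OCC.[Li+] | intermediate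
25 | ethyl (2E,4E,6E)-3,7-dimethylnona-2,4,6-trien-8-ynoate | C#C/C(C)=C/C=C/C(C)=C/C(=O)OCC | intermediate
26 | ethyl (2E,4E,6E,8E)-9-[chloridobis(cyclopentadienyl)zirconio]-3,7-dimethylnona-2,4,6,8-tetraenoate (cyclopentadienyl rings drawn σ-bonded) | CCOC(=O)/C=C(C)/C=C/C=C(C)/C=C/[Zr](Cl)(C1C=CC=C1)C1C=CC=C1 | intermediate
27 | ethyl (2E,4E,6E,8E)-9-cuprio-3,7-dimethylnona-2,4,6,8-tetraenoate (alkenyl organometal of monovalent copper) | CCOC(=O)/C=C(C)/C=C/C=C(C)/C=C/[Cu] | intermediate
28 | ethyl (2E,4E,6E,8E)-3,7-dimethyl-9-{(1R,4R)-2,6,6-trimethyl-4-[(triethylsilyl)oxy]cyclohex-2-en-1-yl}nona-2,4,6,8-tetraenoate | CC1=C[C@H](O[Si](CC)(CC)CC)CC(C)(C)[C@H]1/C=C/C(C)=C/C=C/C(C)=C/C(=O)OCC | intermediate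
29 | (2E,4E,6E,8E)-3,7-dimethyl-9-{(1R,4R)-2,6,6-trimethyl-4-[(triethylsilyl)oxy]cyclohex-2-en-1-yl}nona-2,4,6,8-tetraen-1-ol | CC1=C[C@H](O[Si](CC)(CC)CC)CC(C)(C)[C@H]1/C=C/C(C)=C/C=C/C(C)=C/CO | intermediate
30 | {(2E,4E,6E,8E)-9-[(1R,4R)-4-hydroxy-2,6,6-trimethylcyclohex-2-en-1-yl]-3,7-dimethylnona-2,4,6,8-tetraen-1-yl}triphenylphosphonium bromide | CC1=C[C@H](O)CC(C)(C)[C@H]1/C=C/C(C)=C/C=C/C(C)=C/C[P+](c1ccccc1)(c1ccccc1)c1ccccc1.[Br-] | intermediate
31 | {(2E,4E,6E,8E)-9-[(1R,4R)-4-hydroxy-2,6,6-trimethylcyclohex-2-en-1-yl]-3,7-dimethylnona-2,4,6,8-tetraen-1-ylidene}triphenylphosphorane (ylide of 30) | CC1=C[C@H](O)CC(C)(C)[C@H]1/C=C/C(C)=C/C=C/C(C)=C/C=P(c1ccccc1)(c1ccccc1)c1ccccc1 | intermediate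
32 | (3R,3'R,6'R)-12,19-epoxy-3,3'-dihydroxy-7,8,11,12-tetrahydro-β,ε-caroten-8-one (C40 dihydropyran; C12 epimers; 15E isomer drawn) | CC1=C[C@H](O)CC(C)(C)[C@H]1/C=C/C(C)=C/C=C/C(C)=C/C=C/C=C(C)/C1CC=C(CO1)C(=O)CC1=C(C)C[C@@H](O)CC1(C)C | intermediate
33 | sodium dienolate of 32 (deprotonated at C11, charge drawn on O8) | CC1=C[C@H](O)CC(C)(C)[C@H]1/C=C/C(C)=C/C=C/C(C)=C/C=C/C=C(C)/C1C=CC(CO1)=C([O-])CC1=C(C)C[C@@H](O)CC1(C)C.[Na+] | intermediate
34 | sodium 19-alkoxide of siphonaxanthin | CC1=C[C@H](O)CC(C)(C)[C@H]1/C=C/C(C)=C/C=C/C(C)=C/C=C/C=C(C)/C=C/C=C(\C[O-])C(=O)CC1=C(C)C[C@@H](O)CC1(C)C.[Na+] | intermediate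
35 | (3R,3'R,6'R)-3,19,3'-trihydroxy-7,8-dihydro-β,ε-caroten-8-one (siphonaxanthin) | CC1=C[C@H](O)CC(C)(C)[C@H]1/C=C/C(C)=C/C=C/C(C)=C/C=C/C=C(C)/C=C/C=C(\CO)C(=O)CC1=C(C)C[C@@H](O)CC1(C)C | target

Total step count: 22. Longest linear sequence: 10 steps (1 → 2 → 3 → 4 → 5 → 10 → 11 → 12 → 13 → 32 → 35; the line from 14 through 20, 28, 29, 30 and 32 is equally long).

Steps most likely to fail:

Step 22. The C40 polyene may degrade under alkoxide (methoxide addition to the polyenone, double-bond migration in the ε ring) faster than the pyran opens. The fallback would move the opening to the fragment stage, where no long polyene is present. Setting out from 13, NaOMe in MeOH–THF or DBU in CH2Cl2 would open the pyran to (2E,4E,6E)-7-(hydroxymethyl)-9-[(4R)-4-hydroxy-2,6,6-trimethylcyclohex-1-en-1-yl]-3-methyl-8-oxonona-2,4,6-trienal F1, which could be purified and checked. Wittig olefination of F1 with ylide 31 under the oxirane conditions of step 21, followed by thermal Z to E equilibration, would return to the route at 35.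

Step 18. The tetraenyl copper species may decompose, or may fail to attack the neopentylic γ-carbon, leading to direct substitution at C4' or to recovered picolinate. The fallback would use a shorter and sturdier dienyl nucleophile and finish the chain afterwards. Setting out from 22, HC(OEt)3 and pyridinium tosylate in EtOH would give (3E)-5,5-diethoxy-3-methylpent-3-en-1-yne F2. The same hydrozirconation, copper transmetalation and anti-SN2' substitution with 20 would give triethyl{[(1R,4R)-4-[(1E,3E)-5,5-diethoxy-3-methylpenta-1,3-dien-1-yl]-3,5,5-trimethylcyclohex-2-en-1-yl]oxy}silane F3. Wet SiO2 with oxalic acid would free (2E,4E)-3-methyl-5-{(1R,4R)-2,6,6-trimethyl-4-[(triethylsilyl)oxy]cyclohex-2-en-1-yl}penta-2,4-dienal F4, and Horner–Wadsworth–Emmons olefination of F4 with 24 would return to the route at 28.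

Step 15. Activation of the hindered allylic alcohol may lead to elimination to the cyclohexadiene or to incomplete inversion. The fallback would invert C4' by oxidation and reduction instead of displacement. Setting out from 19, Dess–Martin oxidation would give (6R)-2,4,4-trimethyl-6-[(triethylsilyl)oxy]cyclohex-2-en-1-one F5. LiBH(s-Bu)3 in THF at -78 °C, delivering hydride anti to the silyloxy group, would give (1S,6R)-2,4,4-trimethyl-6-[(triethylsilyl)oxy]cyclohex-2-en-1-ol F6. Acylation of F6 with picolinic acid, dicyclohexylcarbodiimide and 4-(dimethylamino)pyridine would return to the route at 20.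

Further compounds

F1 | step 22 | (2E,4E,6E)-7-(hydroxymethyl)-9-[(4R)-4-hydroxy-2,6,6-trimethylcyclohex-1-en-1-yl]-3-methyl-8-oxonona-2,4,6-trienal | O=C/C=C(C)/C=C/C=C(\CO)C(=O)CC1=C(C)C[C@@H](O)CC1(C)C
F2 | step 18 | (3E)-5,5-diethoxy-3-methylpent-3-en-1-yne | C#C/C(C)=C/C(OCC)OCC
F3 | step 18 | triethyl{[(1R,4R)-4-[(1E,3E)-5,5-diethoxy-3-methylpenta-1,3-dien-1-yl]-3,5,5-trimethylcyclohex-2-en-1-yl]oxy}silane | CC1=C[C@H](O[Si](CC)(CC)CC)CC(C)(C)[C@H]1/C=C/C(C)=C/C(OCC)OCC
F4 | step 18 | (2E,4E)-3-methyl-5-{(1R,4R)-2,6,6-trimethyl-4-[(triethylsilyl)oxy]cyclohex-2-en-1-yl}penta-2,4-dienal | CC1=C[C@H](O[Si](CC)(CC)CC)CC(C)(C)[C@H]1/C=C/C(C)=C/C=O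
F5 | step 15 | (6R)-2,4,4-trimethyl-6-[(triethylsilyl)oxy]cyclohex-2-en-1-one | CC1=CC(C)(C)C[C@@H](O[Si](CC)(CC)CC)C1=O
F6 | step 15 | (1S,6R)-2,4,4-trimethyl-6-[(triethylsilyl)oxy]cyclohex-2-en-1-ol | CC1=CC(C)(C)C[C@@H](O[Si](CC)(CC)CC)[C@H]1O
A1 | direct plan | ethane-1,2-diyl bis(2,6,6-trimethyl-4-oxocyclohex-2-ene-1-carboxylate) | CC1=CC(=O)CC(C)(C)C1C(=O)OCCOC(=O)C1C(C)=CC(=O)CC1(C)C
A2 | direct plan | (1R)-4-(chloromethyl)-3,5,5-trimethylcyclohex-3-en-1-ol | ClCC1=C(C)C[C@@H](O)CC1(C)C
A3 | direct plan | (2E,4E,6E,8E,10E,12E,14E,16E)-17-[(1R,4R)-4-hydroxy-2,6,6-trimethylcyclohex-2-en-1-yl]-6,11,15-trimethyl-2-(tributylstannyl)heptadeca-2,4,6,8,10,12,14,16-octaen-1-ol | CC1=C[C@H](O)CC(C)(C)[C@H]1/C=C/C(C)=C/C=C/C(C)=C/C=C/C=C(C)/C=C/C=C(\CO)[Sn](CCCC)(CCCC)CCCC
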